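**Strategy**

- Cuts: after the five O-benzyl bonds, the oxolane is cut at C2–C3 and O1–C5, which releases 4-(benzyloxy)benzaldehyde (its C=O is O1–C2) and a C3–C4–C5 unit stored as a 2,5-diaryl-2,3-dihydrofuran. That ring is cut at O–C(enol) to a homopropargylic alcohol, this at C4–C5 to a propargylic mesylate plus 2,4-bis(benzyloxy)benzaldehyde, and the mesylate goes back to an ynone cut between C=O and the alkyne.
- Enabling feature: with the ring numbered O1, C2 (4-hydroxyphenyl), C3 (2,4-dihydroxybenzoyl), C4 (4-hydroxybenzyl), C5 (2,4-dihydroxyphenyl), C5 carries an aryl group that stabilises a cation through its ortho and para oxygens and C3 carries an enolisable aroyl group. C3–C4–C5 is therefore a masked 1,3-dipole, and C4 is the one centre that cannot epimerise.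
- Forward order: the chain is joined first (aryl alkyne + Weinreb amide to the ynone, then carbinol, mesylate and propargylation onto the aldehyde). Gold then closes a temporary dihydrofuran ring, and the key step opens that ring while it closes the oxolane, the only ring of the target.
- Stereochemistry: C4 comes from the (R)-carbinol set by Noyori transfer hydrogenation and is relayed with net inversion through an allenylzinc. C2, C3 and C5 settle in the key step under thermodynamic control to the all-trans (2S,3S,4S,5S) array.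

Key step: step 8

Assumption: the all-trans arrangement of the four ring substituents is taken to be the most stable diastereomer, as it is for all-trans 2,5-diaryl-3,4-disubstituted oxolanes, so the equilibration in step 8 is expected to end at the target configuration.

**Route**

Step 1
Reactants: 1 2,4-bis(benzyloxy)benzaldehyde
Product: 2 2,4-bis(benzyloxy)-1-ethynylbenzene
Conditions: dimethyl (1-diazo-2-oxopropyl)phosphonate, K2CO3, MeOH–THF, 0 °C → rt
Reagents that add atoms: dimethyl (1-diazo-2-oxopropyl)phosphonate, CC(=O)C(=[N+]=[N-])P(=O)(OC)OC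
Why: Ohira-Bestmann (Seyferth-Gilbert) homologation, in which methanolysis of the reagent gives the dimethyl (diazomethyl)phosphonate anion that olefinates the aldehyde and, after loss of N2 and a 1,2-hydrogen shift, gives the terminal alkyne under conditions that leave aryl benzyl ethers untouched.

Step 2
Reactants: 3 [4-(benzyloxy)phenyl]acetic acid
Product: 5 2-[4-(benzyloxy)phenyl]-N-methoxy-N-methylacetamide (Weinreb amide), via acyl imidazole 4 (not isolated)
Conditions: CDI, CH2Cl2, rt; then MeNHOMe·HCl, rt
Reagents that add atoms: N,O-dimethylhydroxylamine hydrochloride, Cl.CNOC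
Why: Amide coupling by way of the acyl imidazole 4, which N,O-dimethylhydroxylamine acylates cleanly without any base strong enough to touch the benzylic CH2.

Step 3
Reactants: 2 2,4-bis(benzyloxy)-1-ethynylbenzene; 5 2-[4-(benzyloxy)phenyl]-N-methoxy-N-methylacetamide
Product: 8 1-[4-(benzyloxy)phenyl]-4-[2,4-bis(benzyloxy)phenyl]but-3-yn-2-one (ynone), via lithium acetylide 6 (not isolated), via tetrahedral lithium adduct 7 (not isolated)
Conditions: n-BuLi, THF, −78 °C; then 5, −78 → −40 °C; AcOH in THF at −78 °C
Reagents that add atoms: none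
Why: Weinreb ketone synthesis, in which the weakly basic acetylide 6 adds once to give the chelated adduct 7, and this releases the ynone only on the cold acetic acid quench, so the acidic benzylic ketone never meets base.

Step 4
Reactants: 8 1-[4-(benzyloxy)phenyl]-4-[2,4-bis(benzyloxy)phenyl]but-3-yn-2-one
Product: 9 (2R)-1-[4-(benzyloxy)phenyl]-4-[2,4-bis(benzyloxy)phenyl]but-3-yn-2-ol
Conditions: Ru[(R,R)-TsNCHPhCHPhNH](p-cymene) (preformed 16-electron amido complex, 2 mol %), i-PrOH, rt
Reagents that add atoms: none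
Why: Noyori asymmetric transfer hydrogenation of an alkynyl ketone, in which the ruthenium hydride and N–H deliver hydrogen to the carbonyl alone through an outer-sphere six-membered transition state with the alkynyl group in the place an aryl group takes with aryl ketones, so the (R,R)-ligand should give the (R)-carbinol, and the base-free amido complex (the chloride precatalyst would need KOH) spares the enolisable ynone and the triple bond.

Step 5
Reactants: 9 (2R)-1-[4-(benzyloxy)phenyl]-4-[2,4-bis(benzyloxy)phenyl]but-3-yn-2-ol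
Product: 10 (2R)-1-[4-(benzyloxy)phenyl]-4-[2,4-bis(benzyloxy)phenyl]but-3-yn-2-yl methanesulfonate
Conditions: MsCl, Et3N, CH2Cl2, −78 °C; cold aqueous wash, used crude at once
Reagents that add atoms: methanesulfonyl chloride, CS(=O)(=O)Cl
Why: Sulfonylation at oxygen (by way of sulfene) leaves the C–O bond and thus the R configuration untouched, and the low temperature and immediate use answer the readiness of this electron-rich propargylic mesylate to ionise.

Step 6
Reactants: 10 (2R)-1-[4-(benzyloxy)phenyl]-4-[2,4-bis(benzyloxy)phenyl]but-3-yn-2-yl methanesulfonate; 1 2,4-bis(benzyloxy)benzaldehyde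
Product: 12 (1S,2S)-2-[4-(benzyloxy)benzyl]-1,4-bis[2,4-bis(benzyloxy)phenyl]but-3-yn-1-ol (anti homopropargylic alcohol), via allenylzinc 11 (not isolated)
Conditions: Pd(OAc)2 (5 mol %), PPh3 (5 mol %), Et2Zn (3 equiv), THF, −78 → −20 °C; aq NH4Cl
Reagents that add atoms: none
Why: Marshall propargylation, in which zerovalent palladium (formed from Pd(OAc)2, PPh3 and Et2Zn) displaces the mesylate in an anti SN2′ sense, transmetalation with retention gives the (aS)-allenylzinc 11, and this adds to aldehyde 1 through a cyclic six-membered transition state (syn SE2′), which forms the C4–C5 bond with net inversion at the former carbinol carbon (R becomes S at C4) and places the new carbinol anti (1S); that carbinol centre need not be pure because step 8 resets it.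

Step 7
Reactants: 12 (1S,2S)-2-[4-(benzyloxy)benzyl]-1,4-bis[2,4-bis(benzyloxy)phenyl]but-3-yn-1-ol
Product: 13 (2S,3S)-3-[4-(benzyloxy)benzyl]-2,5-bis[2,4-bis(benzyloxy)phenyl]-2,3-dihydrofuran
Conditions: Ph3PAuCl (2 mol %), AgOTf (2 mol %), 4 Å MS, CH2Cl2, 0 °C → rt; Et3N, filtration through basic Al2O3, used directly
Reagents that add atoms: none
Why: Gold-catalysed 5-endo-dig cycloisomerisation (intramolecular hydroalkoxylation), in which Ph3PAu+ (monovalent gold) activates the alkyne, the hydroxyl adds to the aryl-bearing carbon that carries the greater positive charge next to the 2,4-dialkoxyphenyl ring, and protodeauration releases the enol ether in an isomerisation that keeps every atom and both stereocentres of 12.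

Step 8
Reactants: 13 (2S,3S)-3-[4-(benzyloxy)benzyl]-2,5-bis[2,4-bis(benzyloxy)phenyl]-2,3-dihydrofuran; 14 4-(benzyloxy)benzaldehyde
Product: 17 [(2S,3S,4S,5S)-4-[4-(benzyloxy)benzyl]-5-[2,4-bis(benzyloxy)phenyl]-2-[4-(benzyloxy)phenyl]oxolan-3-yl][2,4-bis(benzyloxy)phenyl]methanone (pentabenzyl ether of the target), via oxocarbenium aldolate 15 (not isolated), via ring-opened benzylic cation 16 (not isolated)
Conditions: Sn(OTf)2 (10 mol %), 4 Å MS, CH2Cl2, −78 → 0 °C, held until the isomer ratio is constant; Et3N
Reagents that add atoms: none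
Why: Proposed new method: Sn(OTf)2 activates aldehyde 14 and the enol ether carbon of 13 (ring C3 of the target) adds to it in a Mukaiyama-type aldol step that forms C2–C3 and the 2-aryl oxocarbenium aldolate 15; the O–C5 bond of 15 then heterolyses, because the leaving group is a neutral aryl ketone and the cation of 16 is a 2,4-dialkoxybenzyl, quinone-methide-like cation, and the tin-bound aldolate oxygen captures C5, so that the aldehyde oxygen becomes O1, the old ring oxygen becomes the ketone oxygen and all atoms of 13 and 14 are kept. The closest known reaction types are the Lewis acid catalysed [3+2] annulation of donor-acceptor cyclopropanes with aldehydes to 2,5-diaryl oxolanes (13 is the Cloke-Wilson isomer of such a cyclopropane and so cannot divert by that rearrangement), the Mukaiyama aldol addition of enol ethers and the alkyne Prins cyclisation of homopropargylic alcohols with aldehydes to 3-acyl oxolanes. The one ring of the target, O1–C2–C3–C4–C5, closes by 5-exo-trig attack of the aldolate oxygen on the benzylic cation (the exocyclic C5=aryl bond of its quinone methide form) as the temporary dihydrofuran ring opens. C2, C3 and C5 are all under thermodynamic control relative to the fixed C4: aldol addition, Lewis acid enolisation at C3 and ionisation at C5 are reversible, so the 4-benzyl group steers each neighbour trans in turn (4,5-trans, 3,4-trans, 2,3-trans), which is the (2S,3S,4S,5S) array. The step needs carbon attack by C3 on the aldehyde, secured by the polarised 2-aryl enol ether; capture of the C5 cation and not loss of the C4 proton or Friedel-Crafts closure, secured by the cold non-basic medium, the fast intramolecular five-ring capture and the fact that every ring position able to reach the cation is meta to its ether oxygens; and the all-trans array, secured by the reversibility of the three steps.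

Step 9
Reactants: 17 pentabenzyl ether of the target
Product: 18 (2,4-dihydroxyphenyl)[(2S,3S,4S,5S)-5-(2,4-dihydroxyphenyl)-4-(4-hydroxybenzyl)-2-(4-hydroxyphenyl)oxolan-3-yl]methanone (CNP0181717.2)
Conditions: H2 (1 atm), 10% Pd/C, EtOAc–THF, rt, stopped at the end of uptake
Reagents that add atoms: none
Why: Hydrogenolysis of aryl benzyl ethers over Pd/C, in which the five ArO–CH2Ph bonds cleave far faster than the hindered secondary benzylic C–O bonds of the ring and the hydrogen-bonded 2-hydroxyaryl ketone is slow to reduce in a neutral medium, so stopping at the end of uptake should give the pentaphenol with all four stereocentres untouched.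

**Compound list**

1 | 2,4-bis(benzyloxy)benzaldehyde | O=Cc1ccc(OCc2ccccc2)cc1OCc1ccccc1 | starting material
2 | 2,4-bis(benzyloxy)-1-ethynylbenzene | C#Cc1ccc(OCc2ccccc2)cc1OCc1ccccc1 | intermediate
3 | [4-(benzyloxy)phenyl]acetic acid | OC(=O)Cc1ccc(OCc2ccccc2)cc1 | starting material
4 | 2-[4-(benzyloxy)phenyl]-1-(imidazol-1-yl)ethan-1-one (acyl imidazole) | O=C(Cc1ccc(OCc2ccccc2)cc1)n1ccnc1 | intermediate (not isolated)
5 | 2-[4-(benzyloxy)phenyl]-N-methoxy-N-methylacetamide | CON(C)C(=O)Cc1ccc(OCc2ccccc2)cc1 | intermediate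
6 | lithium [2,4-bis(benzyloxy)phenyl]ethynide | [Li]C#Cc1ccc(OCc2ccccc2)cc1OCc1ccccc1 | intermediate (not isolated)
7 | lithium 1-[4-(benzyloxy)phenyl]-4-[2,4-bis(benzyloxy)phenyl]-2-[methoxy(methyl)amino]but-3-yn-2-olate (tetrahedral adduct, racemic centre) | [Li]OC(Cc1ccc(OCc2ccccc2)cc1)(C#Cc1ccc(OCc2ccccc2)cc1OCc1ccccc1)N(C)OC | intermediate (not isolated)
8 | 1-[4-(benzyloxy)phenyl]-4-[2,4-bis(benzyloxy)phenyl]but-3-yn-2-one | O=C(Cc1ccc(OCc2ccccc2)cc1)C#Cc1ccc(OCc2ccccc2)cc1OCc1ccccc1 | intermediate
9 | (2R)-1-[4-(benzyloxy)phenyl]-4-[2,4-bis(benzyloxy)phenyl]but-3-yn-2-ol | O[C@H](Cc1ccc(OCc2ccccc2)cc1)C#Cc1ccc(OCc2ccccc2)cc1OCc1ccccc1 | intermediate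
10 | (2R)-1-[4-(benzyloxy)phenyl]-4-[2,4-bis(benzyloxy)phenyl]but-3-yn-2-yl methanesulfonate | CS(=O)(=O)O[C@H](Cc1ccc(OCc2ccccc2)cc1)C#Cc1ccc(OCc2ccccc2)cc1OCc1ccccc1 | intermediate
11 | ethyl{(aS)-1-[2,4-bis(benzyloxy)phenyl]-4-[4-(benzyloxy)phenyl]buta-1,2-dien-1-yl}zinc (allenylzinc, P helicity) | CC[Zn]C(c1ccc(OCc2ccccc2)cc1OCc1ccccc1)=[C@@]=C([H])Cc1ccc(OCc2ccccc2)cc1 | intermediate (not isolated)
12 | (1S,2S)-2-[4-(benzyloxy)benzyl]-1,4-bis[2,4-bis(benzyloxy)phenyl]but-3-yn-1-ol | O[C@H](c1ccc(OCc2ccccc2)cc1OCc1ccccc1)[C@@H](Cc1ccc(OCc2ccccc2)cc1)C#Cc1ccc(OCc2ccccc2)cc1OCc1ccccc1 | intermediate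
13 | (2S,3S)-3-[4-(benzyloxy)benzyl]-2,5-bis[2,4-bis(benzyloxy)phenyl]-2,3-dihydrofuran (2,3-trans) | C1(c2ccc(OCc3ccccc3)cc2OCc2ccccc2)=C[C@H](Cc2ccc(OCc3ccccc3)cc2)[C@@H](c2ccc(OCc3ccccc3)cc2OCc2ccccc2)O1 | intermediate
14 | 4-(benzyloxy)benzaldehyde | O=Cc1ccc(OCc2ccccc2)cc1 | starting material
15 | oxocarbenium aldolate: (4S,5S)-4-[4-(benzyloxy)benzyl]-2,5-bis[2,4-bis(benzyloxy)phenyl]-3-{[4-(benzyloxy)phenyl](oxido)methyl}-4,5-dihydro-3H-furan-1-ium, drawn as the free zwitterion (oxido group bound to tin; the two new carbons not yet settled) | [O-]C(c1ccc(OCc2ccccc2)cc1)C1[C@H](Cc2ccc(OCc3ccccc3)cc2)[C@@H](c2ccc(OCc3ccccc3)cc2OCc2ccccc2)[O+]=C1c1ccc(OCc2ccccc2)cc1OCc1ccccc1 | intermediate (not isolated)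
16 | ring-opened benzylic cation: the aryl ketone with the 2,4-bis(benzyloxy)benzyl cation at C5 and the tin-bound alkoxide at C2, drawn as the free zwitterion (benzyl-bearing carbon as in 13) | [O-]C(c1ccc(OCc2ccccc2)cc1)C(C(=O)c1ccc(OCc2ccccc2)cc1OCc1ccccc1)[C@H](Cc1ccc(OCc2ccccc2)cc1)[CH+]c1ccc(OCc2ccccc2)cc1OCc1ccccc1 | intermediate (not isolated)
17 | [(2S,3S,4S,5S)-4-[4-(benzyloxy)benzyl]-5-[2,4-bis(benzyloxy)phenyl]-2-[4-(benzyloxy)phenyl]oxolan-3-yl][2,4-bis(benzyloxy)phenyl]methanone (all-trans) | O=C(c1ccc(OCc2ccccc2)cc1OCc1ccccc1)[C@H]1[C@H](Cc2ccc(OCc3ccccc3)cc2)[C@@H](c2ccc(OCc3ccccc3)cc2OCc2ccccc2)O[C@@H]1c1ccc(OCc2ccccc2)cc1 | intermediate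
18 | (2,4-dihydroxyphenyl)[(2S,3S,4S,5S)-5-(2,4-dihydroxyphenyl)-4-(4-hydroxybenzyl)-2-(4-hydroxyphenyl)oxolan-3-yl]methanone | O=C(c1ccc(O)cc1O)[C@H]1[C@H](Cc2ccc(O)cc2)[C@@H](c2ccc(O)cc2O)O[C@@H]1c1ccc(O)cc1 | target

**Count and risks**

Total: 9 steps. Longest linear sequence: 8 steps (1 → 2 → 8 → 9 → 10 → 12 → 13 → 17 → 18; the branch from 3 through 5 is equally long).

Steps most likely to fail:

1. Step 8 (new method). The C5 cation may lose the C4 proton to a styrene before the aldolate captures it, the enol ether may simply be hydrolysed by traces of water, or equilibration may stop short of the all-trans isomer. The fallback uses known chemistry, sets out from 13 and returns at 17, and makes the same two bonds in separate conventional operations. Enol ether 13 is hydrolysed (PPTS, THF–H2O, rt) to the γ-hydroxy ketone (3S,4S)-3-[4-(benzyloxy)benzyl]-1,4-bis[2,4-bis(benzyloxy)phenyl]-4-hydroxybutan-1-one F1. The hydroxyl is silylated (TBSCl, imidazole, DMF) to the silyl ether F2. Its lithium enolate (LiHMDS, THF, −78 °C) is added to aldehyde 14 to give the aldol adduct F3 as a mixture at the two new carbons. Catalytic TsOH·H2O in CH2Cl2 should then ionise the silyloxy-bearing 2,4-bis(benzyloxy)benzylic carbon and let the aldol hydroxyl close the oxolane, the cyclodehydration long used for 1,4-diaryl-1,4-diols, with acid equilibration to the all-trans 17.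

2. Step 6 (with the mesylate of step 5). The electron-rich aryl-alkynyl mesylate may ionise or eliminate before palladium inserts, the allenylmetal may lose its configuration, or addition to the electron-rich ortho-substituted aldehyde may be too slow. The fallback sets out from 5 (with 1) and returns at 12; it takes the aryl group off the alkyne for the propargylation and puts it back afterwards. Commercial lithium (trimethylsilyl)acetylide is acylated by 5 to the silyl ynone 1-[4-(benzyloxy)phenyl]-4-(trimethylsilyl)but-3-yn-2-one F4. The transfer hydrogenation of step 4 gives the (R)-alcohol F5, and MsCl/Et3N gives its mesylate F6, a stable substrate of the best-precedented kind for this propargylation. The conditions of step 6 with aldehyde 1 give the silylated anti homopropargylic alcohol F7. K2CO3 in MeOH removes the silyl group to the terminal alkyne F8. Sonogashira coupling with 1-bromo-2,4-bis(benzyloxy)benzene (the dibenzyl ether of 4-bromoresorcinol; PdCl2(MeCN)2, XPhos, Cs2CO3, MeCN, 70 °C) restores the aryl group and gives 12.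

3. Step 9. Over-reduction may occur: hydrogenolysis of the benzylic C–O bonds of the ring once the phenols are free, or reduction of the aryl ketone. The fallback sets out from 17 and returns at 18. It is a non-reductive debenzylation with BCl3 and pentamethylbenzene as benzyl cation scavenger in CH2Cl2 at −78 °C, which cannot reduce either function; any reversible ionisation at C5 should return the all-trans ring. It makes no new compound (entry F0).

**Further compounds**

F1 | step 8 | (3S,4S)-3-[4-(benzyloxy)benzyl]-1,4-bis[2,4-bis(benzyloxy)phenyl]-4-hydroxybutan-1-one | O=C(c1ccc(OCc2ccccc2)cc1OCc1ccccc1)C[C@H](Cc1ccc(OCc2ccccc2)cc1)[C@H](O)c1ccc(OCc2ccccc2)cc1OCc1ccccc1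
F2 | step 8 | (3S,4S)-3-[4-(benzyloxy)benzyl]-1,4-bis[2,4-bis(benzyloxy)phenyl]-4-[(tert-butyldimethylsilyl)oxy]butan-1-one | O=C(c1ccc(OCc2ccccc2)cc1OCc1ccccc1)C[C@H](Cc1ccc(OCc2ccccc2)cc1)[C@H](O[Si](C)(C)C(C)(C)C)c1ccc(OCc2ccccc2)cc1OCc1ccccc1
F3 | step 8 | (3S,4S)-3-[4-(benzyloxy)benzyl]-2-{[4-(benzyloxy)phenyl](hydroxy)methyl}-1,4-bis[2,4-bis(benzyloxy)phenyl]-4-[(tert-butyldimethylsilyl)oxy]butan-1-one, mixture at C2 and the new carbinol carbon | OC(c1ccc(OCc2ccccc2)cc1)C(C(=O)c1ccc(OCc2ccccc2)cc1OCc1ccccc1)[C@H](Cc1ccc(OCc2ccccc2)cc1)[C@H](O[Si](C)(C)C(C)(C)C)c1ccc(OCc2ccccc2)cc1OCc1ccccc1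
F4 | step 6 | 1-[4-(benzyloxy)phenyl]-4-(trimethylsilyl)but-3-yn-2-one | O=C(Cc1ccc(OCc2ccccc2)cc1)C#C[Si](C)(C)C
F5 | step 6 | (2R)-1-[4-(benzyloxy)phenyl]-4-(trimethylsilyl)but-3-yn-2-ol | O[C@H](Cc1ccc(OCc2ccccc2)cc1)C#C[Si](C)(C)C
F6 | step 6 | (2R)-1-[4-(benzyloxy)phenyl]-4-(trimethylsilyl)but-3-yn-2-yl methanesulfonate | CS(=O)(=O)O[C@H](Cc1ccc(OCc2ccccc2)cc1)C#C[Si](C)(C)C
F7 | step 6 | (1S,2S)-2-[4-(benzyloxy)benzyl]-1-[2,4-bis(benzyloxy)phenyl]-4-(trimethylsilyl)but-3-yn-1-ol | O[C@H](c1ccc(OCc2ccccc2)cc1OCc1ccccc1)[C@@H](Cc1ccc(OCc2ccccc2)cc1)C#C[Si](C)(C)C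
F8 | step 6 | (1S,2S)-2-[4-(benzyloxy)benzyl]-1-[2,4-bis(benzyloxy)phenyl]but-3-yn-1-ol | O[C@H](c1ccc(OCc2ccccc2)cc1OCc1ccccc1)[C@@H](Cc1ccc(OCc2ccccc2)cc1)C#C
F0 | step 9 | none | none
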